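**Strategy.** Everything rests on breaking the two O–CH3 bonds, at O7 of ring A and O4' of ring B, last. One biocatalytic pot (a 4'- and a 7-selective O-methyltransferase, cofactor regenerated from methyl iodide) forms both bonds at neutral pH on the unprotected pentol (2R,3R)-8-prenyltaxifolin. The step exploits three features. O5–H is chelated to the C4 carbonyl, O3–H is aliphatic, and O3'/O4' of the ring B catechol can only be told apart by an active site. In addition, C2/C3 of ring C would not survive basic alkylation. The pentol comes from (+)-taxifolin, which supplies both stereocentres, by O5 prenylation and a Claisen–Cope relay to C8.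

Key step: step 5

Structure check: the target SMILES decodes as the trans-(2R,3R) dihydroflavonol with 5-OH, 7-OMe, 8-prenyl, 3'-OH and 4'-OMe. C2 and C3 have the same configuration as in (+)-taxifolin, so no structure needs correcting.

Assumption: commercial larch-derived (+)-taxifolin is taken as the single (2R,3R) enantiomer. The three methyltransferases are taken as recombinant catalysts from synthetic genes expressed in E. coli, chosen by a small panel screen.

**Step 1**
Reactants: 1 (+)-taxifolin
Product: 2 (2R,3R)-3,7,3',4'-tetra-O-acetyltaxifolin (5-OH free)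
Conditions: Ac2O (4.3 equiv), pyridine, no DMAP, 0 °C to rt
Reagents that add atoms: acetic anhydride, CC(=O)OC(C)=O
Why: Chemoselective pyridine-mediated O-acetylation esterifies the three free phenols and then the secondary 3-OH well before the 5-OH, whose hydrogen bond to the C4 carbonyl makes it the least nucleophilic hydroxyl, and pyridine is too weak a base to open ring C, so C2 and C3 stay (R,R).

**Step 2**
Reactants: 2 (2R,3R)-3,7,3',4'-tetra-O-acetyltaxifolin; 3 3-methylbut-2-en-1-ol (prenol)
Product: 4 (2R,3R)-3,7,3',4'-tetra-O-acetyl-5-O-prenyltaxifolin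
Conditions: 3 (1.5 equiv), PPh3, DIAD, THF, 0 °C to rt
Reagents that add atoms: 3-methylbut-2-en-1-ol (3), CC(C)=CCO
Why: In this Mitsunobu etherification the 5-OH is the only acidic proton left, the primary allylic alcohol is activated as its oxyphosphonium salt and displaced at CH2 without allylic transposition, the neutral medium avoids the acetate scrambling and ring C opening that an allyl halide plus carbonate base would invite, and the 3-acetate blocks Mitsunobu dehydration at C3.

**Step 3**
Reactants: 4 (2R,3R)-3,7,3',4'-tetra-O-acetyl-5-O-prenyltaxifolin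
Product: 7 (2R,3R)-3,7,3',4'-tetra-O-acetyl-8-prenyltaxifolin, via C6 reverse-prenyl ortho-dienone 5 (not isolated), via C8 prenyl para-dienone 6 (not isolated)
Conditions: Eu(fod)3 (10 mol %; fod = 6,6,7,7,8,8,8-heptafluoro-2,2-dimethyloctane-3,5-dionate), acid-free CHCl3, argon, 60 °C
Reagents that add atoms: none
Why: In this Lewis-acid-catalysed tandem aromatic Claisen–Cope (para-Claisen) rearrangement, trivalent europium bound to the C4 carbonyl and O5 lowers the barrier of the [3,3] shift to C6, the crowded dienone 5 flanked by the 7-acetate undergoes a second [3,3] shift to C8 faster than it enolises, the double allyl inversion restores a linear prenyl group, and tautomerisation of 6 rearomatises ring A without touching C2, C3 or the esters.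

**Step 4**
Reactants: 7 (2R,3R)-3,7,3',4'-tetra-O-acetyl-8-prenyltaxifolin
Product: 8 (2R,3R)-8-prenyltaxifolin
Conditions: HCl (cat., about 0.3 M) in dry MeOH, argon, rt; partition between EtOAc and pH 6 buffer
Reagents that add atoms: none
Why: Acid-catalysed transesterification (methanolysis) removes aryl and secondary acetates alike without ever generating phenoxides, which shuts off ring C opening, C2/C3 epimerisation and aerial oxidation to the flavonol, and dilute methanolic HCl at room temperature is the medium in which acetal groups are routinely taken off prenylated flavonoids with the alkene intact.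

**Step 5**
Reactants: 8 (2R,3R)-8-prenyltaxifolin; 9 methyl iodide
Product: 11 target, (2R,3R)-7,4'-di-O-methyl-8-prenyltaxifolin, via 4'-O-methyl-8-prenyltaxifolin 10 (not isolated)
Conditions: flavonoid 4'-O-methyltransferase (e.g. MpOMT4 or SOMT-2 type), then flavonoid 7-O-methyltransferase (e.g. rice NOMT or SaOMT-2 type) added to the same pot, halide methyltransferase, S-adenosyl-L-homocysteine (2 mol %), 9 (4 equiv), degassed K2HPO4/KH2PO4 buffer pH 7.5, 10% DMSO, N2, sealed vessel, 28 °C; EtOAc extraction, chromatography
Reagents that add atoms: methyl iodide (9), CI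
Why: In each O-methyltransferase an active-site histidine takes the proton of the one phenol held beside the cofactor and the phenoxide attacks the sulfonium methyl of S-adenosylmethionine in a one-step, in-line SN2 transfer, after which the halide methyltransferase re-methylates the released S-adenosylhomocysteine with 9, so the cofactor stays catalytic and product inhibition is relieved. The closest known reaction type is the S-adenosylmethionine-dependent O7- and O4'-methylation of flavanones, dihydroflavonols and 8-prenylflavonols (sakuranetin-, hesperetin- and icaritin-type tailoring) coupled to halide-methyltransferase recycling, here applied to a new member of the same substrate class. No ring is closed and no stereocentre is made; C2 and C3 are carried through unchanged, because pH 7.5 and 28 °C lie below the conditions at which ring C opens or C3 enolises. The selectivity needed is O4' over O3' in ring B and O7 over O5 and O3 in rings A and C: the first is decided only by the binding pose in the 4'-enzyme, the second by the pose in the 7-enzyme and backed by the substrate, since O5–H is tied to C4=O and O3–H is a weakly acidic secondary alcohol. Dosing the 4'-enzyme first caps the autoxidisable catechol early and funnels the material through the single intermediate 10, and an enzyme panel is screened beforehand because the C8 side chain sits ortho to O7. Free 9 does not alkylate phenols or the prenyl alkene at a meaningful rate at this pH, so background methylation should not erode the enzymatic regiocontrol.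

**Compound list**
1 | (+)-taxifolin, (2R,3R)-2-(3,4-dihydroxyphenyl)-3,5,7-trihydroxychroman-4-one | Oc1ccc([C@H]2Oc3cc(O)cc(O)c3C(=O)[C@@H]2O)cc1O | starting material
2 | (2R,3R)-3,7,3',4'-tetra-O-acetyltaxifolin, 5-OH free | CC(=O)Oc1ccc([C@H]2Oc3cc(OC(C)=O)cc(O)c3C(=O)[C@@H]2OC(C)=O)cc1OC(C)=O | intermediate
3 | 3-methylbut-2-en-1-ol (prenol) | CC(C)=CCO | starting material
4 | (2R,3R)-3,7,3',4'-tetra-O-acetyl-5-O-prenyltaxifolin | CC(=O)Oc1ccc([C@H]2Oc3cc(OC(C)=O)cc(OCC=C(C)C)c3C(=O)[C@@H]2OC(C)=O)cc1OC(C)=O | intermediate
5 | ortho-dienone: ring A dearomatised, C5=O, C6 bearing H and 1,1-dimethylallyl (C6 epimers), C7=C8 and C4a=C8a, (2R,3R) retained | CC(=O)Oc1ccc([C@H]2OC3=C(C(=O)[C@@H]2OC(C)=O)C(=O)C(C(C)(C)C=C)C(OC(C)=O)=C3)cc1OC(C)=O | intermediate (not isolated)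
6 | para-dienone: C5=O, C6=C7, C8 bearing H and prenyl (C8 epimers), C4a=C8a, (2R,3R) retained | CC(=O)Oc1ccc([C@H]2OC3=C(C(=O)[C@@H]2OC(C)=O)C(=O)C=C(OC(C)=O)C3CC=C(C)C)cc1OC(C)=O | intermediate (not isolated)
7 | (2R,3R)-3,7,3',4'-tetra-O-acetyl-8-prenyltaxifolin | CC(=O)Oc1ccc([C@H]2Oc3c(CC=C(C)C)c(OC(C)=O)cc(O)c3C(=O)[C@@H]2OC(C)=O)cc1OC(C)=O | intermediate
8 | (2R,3R)-8-prenyltaxifolin | Oc1ccc([C@H]2Oc3c(CC=C(C)C)c(O)cc(O)c3C(=O)[C@@H]2O)cc1O | intermediate
9 | methyl iodide | CI | starting material
10 | (2R,3R)-4'-O-methyl-8-prenyltaxifolin | COc1ccc([C@H]2Oc3c(CC=C(C)C)c(O)cc(O)c3C(=O)[C@@H]2O)cc1O | intermediate (not isolated)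
11 | (2R,3R)-3,5-dihydroxy-2-(3-hydroxy-4-methoxyphenyl)-7-methoxy-8-(3-methylbut-2-enyl)chroman-4-one | COc1ccc([C@H]2Oc3c(CC=C(C)C)c(OC)cc(O)c3C(=O)[C@@H]2O)cc1O | target

Total step count: 5. Longest linear sequence: 5 (1 → 2 → 4 → 7 → 8 → 11).

**Steps most likely to fail**

**Step 5.**
- Risk: non-productive binding. The C8 side chain ortho to O7 may keep ring A out of the pocket of the 7-enzyme. Ring B may also dock in the flipped pose, so that methyl transfer drifts to O3'.
- Fallback (methylate before prenylating), setting out from 1. The same enzyme pair with 9 and cofactor recycling is applied to the unprenylated, native-type substrate to give (2R,3R)-7,4'-di-O-methyltaxifolin F1.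
- Ac2O in pyridine caps O3 and O3' to give (2R,3R)-3,3'-di-O-acetyl-7,4'-di-O-methyltaxifolin F2.
- Mitsunobu coupling with 3 gives (2R,3R)-3,3'-di-O-acetyl-7,4'-di-O-methyl-5-O-prenyltaxifolin F3.
- Eu(fod)3-catalysed Claisen–Cope rearrangement gives (2R,3R)-3,3'-di-O-acetyl-7,4'-di-O-methyl-8-prenyltaxifolin F4.
- Methanolic HCl removes both acetates, and the sequence comes back to the route at 11. With O7 already methylated, no phenol flanks the prenyl group during the acid step.

**Step 3.**
- Risk: the relay may stop after the first sigmatropic shift, if enolisation of the dienone outruns the Cope step. That would leave the reverse-prenyl group at C6. The Lewis acid may also ionise the allyl ether, with loss of the prenyl group.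
- Fallback (electrophilic C-prenylation instead of a sigmatropic relay), setting out from 1. Friedel–Crafts alkylation with 2-methylbut-3-en-2-ol and BF3·OEt2 in dioxane at rt attacks the phloroglucinol-type ring A directly.
- 8 is separated by reversed-phase chromatography from its regioisomer (2R,3R)-6-prenyltaxifolin F5. The route is rejoined at 8, with steps 1 to 4 bypassed.

**Step 4.**
- Risk: acid-promoted attack of the freed 7-OH on the protonated prenyl alkene (chroman closure), addition of methanol to the alkene, or stalled cleavage of the hindered 3-acetate.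
- Fallback (fluoride-labile instead of acid-labile masking), setting out from 1. TBSCl and imidazole in DMF give (2R,3R)-3,7,3',4'-tetrakis-O-(tert-butyldimethylsilyl)taxifolin F6, with the chelated 5-OH again left free.
- Mitsunobu coupling with 3 gives (2R,3R)-3,7,3',4'-tetrakis-O-(tert-butyldimethylsilyl)-5-O-prenyltaxifolin F7.
- Eu(fod)3-catalysed Claisen–Cope rearrangement gives (2R,3R)-3,7,3',4'-tetrakis-O-(tert-butyldimethylsilyl)-8-prenyltaxifolin F8.
- Et3N·3HF in THF at rt removes all four silyl groups, and the route is rejoined at 8.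

**Further compounds**
F1 | step 5 | (2R,3R)-7,4'-di-O-methyltaxifolin | COc1ccc([C@H]2Oc3cc(OC)cc(O)c3C(=O)[C@@H]2O)cc1O
F2 | step 5 | (2R,3R)-3,3'-di-O-acetyl-7,4'-di-O-methyltaxifolin | COc1ccc([C@H]2Oc3cc(OC)cc(O)c3C(=O)[C@@H]2OC(C)=O)cc1OC(C)=O
F3 | step 5 | (2R,3R)-3,3'-di-O-acetyl-7,4'-di-O-methyl-5-O-prenyltaxifolin | COc1ccc([C@H]2Oc3cc(OC)cc(OCC=C(C)C)c3C(=O)[C@@H]2OC(C)=O)cc1OC(C)=O
F4 | step 5 | (2R,3R)-3,3'-di-O-acetyl-7,4'-di-O-methyl-8-prenyltaxifolin | COc1ccc([C@H]2Oc3c(CC=C(C)C)c(OC)cc(O)c3C(=O)[C@@H]2OC(C)=O)cc1OC(C)=O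
F5 | step 3 | (2R,3R)-6-prenyltaxifolin | Oc1ccc([C@H]2Oc3cc(O)c(CC=C(C)C)c(O)c3C(=O)[C@@H]2O)cc1O
F6 | step 4 | (2R,3R)-3,7,3',4'-tetrakis-O-(tert-butyldimethylsilyl)taxifolin | CC(C)(C)[Si](C)(C)Oc1ccc([C@H]2Oc3cc(O[Si](C)(C)C(C)(C)C)cc(O)c3C(=O)[C@@H]2O[Si](C)(C)C(C)(C)C)cc1O[Si](C)(C)C(C)(C)C
F7 | step 4 | (2R,3R)-3,7,3',4'-tetrakis-O-(tert-butyldimethylsilyl)-5-O-prenyltaxifolin | CC(C)(C)[Si](C)(C)Oc1ccc([C@H]2Oc3cc(O[Si](C)(C)C(C)(C)C)cc(OCC=C(C)C)c3C(=O)[C@@H]2O[Si](C)(C)C(C)(C)C)cc1O[Si](C)(C)C(C)(C)C
F8 | step 4 | (2R,3R)-3,7,3',4'-tetrakis-O-(tert-butyldimethylsilyl)-8-prenyltaxifolin | CC(C)(C)[Si](C)(C)Oc1ccc([C@H]2Oc3c(CC=C(C)C)c(O[Si](C)(C)C(C)(C)C)cc(O)c3C(=O)[C@@H]2O[Si](C)(C)C(C)(C)C)cc1O[Si](C)(C)C(C)(C)C
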